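**Retrosynthetic overview**

- The strategy rests on the C7'≡C8' triple bond that links ring B carbon C6' to the polyene. The whole C8–C8' chain is the symmetric all-E C20 dialdehyde (crocetin dialdehyde), so C8 and C8' are both former formyl carbons.
- Last C–C bond: C7'–C8'. The lithiated ring B allylic sulfone (C7' as CH2SO2Ph, cis-3',4'-bis-TBS ether) adds to the C8' formyl group of the ring A C30 aldehyde; phosphate and sulfinate are then eliminated in the same pot, and the three silyl ethers are removed.
- The C30 aldehyde is made the same way at C7–C8, from the ring A sulfone and the mono(dimethyl acetal) of the dialdehyde.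
- Both six-membered rings come intact from (4R,6R)-actinol. Ring A: enol triflate, carbonylation, reduction, sulfinate displacement. Ring B: dehydrogenation to the enone, sulfonylmethyl addition, oxidative 1,3-transposition, cis-selective ketone reduction.
- No ring is formed anywhere in the route.

Key step: step 13

Remark on the chemistry (assumption): a free formyl group is not expected to survive the excess amide base of the double elimination, so the dialdehyde enters the first union as its mono(dimethyl acetal); actinol, crocetin dialdehyde and methyl phenyl sulfone are taken as commercial, and the ring B diol is cis (3'S,4'R) as read from the SMILES.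

**Route**

Step 1
Reactants: 1 (4R,6R)-4-hydroxy-2,2,6-trimethylcyclohexan-1-one (actinol)
Product: 2 (4R,6R)-4-[(tert-butyldimethylsilyl)oxy]-2,2,6-trimethylcyclohexan-1-one
Conditions: TBSCl, imidazole, DMF, rt
Reagents that add atoms: tert-butyldimethylsilyl chloride, CC(C)(C)[Si](C)(C)Cl
Why: Standard silylation of an unhindered secondary alcohol, which touches neither stereocentre.

Step 2
Reactants: 2 (4R,6R)-4-[(tert-butyldimethylsilyl)oxy]-2,2,6-trimethylcyclohexan-1-one
Product: 3 (4R)-4-[(tert-butyldimethylsilyl)oxy]-2,6,6-trimethylcyclohex-1-en-1-yl trifluoromethanesulfonate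
Conditions: LiN(i-Pr)2, THF, –78 → 0 °C; PhNTf2, –78 °C → rt
Reagents that add atoms: N-phenylbis(trifluoromethanesulfonimide), O=S(=O)(N(c1ccccc1)S(=O)(=O)C(F)(F)F)C(F)(F)F
Why: Enol triflate formation from a ketone with a single enolisable position (the other α-carbon is quaternary), so only one enolate and one triflate can form; the methyl-bearing centre is erased on purpose and the silyloxy centre is remote.

Step 3
Reactants: 3 (4R)-4-[(tert-butyldimethylsilyl)oxy]-2,6,6-trimethylcyclohex-1-en-1-yl trifluoromethanesulfonate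
Product: 4 methyl (4R)-4-[(tert-butyldimethylsilyl)oxy]-2,6,6-trimethylcyclohex-1-ene-1-carboxylate
Conditions: Pd(OAc)2 (cat.), PPh3, CO (1 atm), MeOH, Et3N, DMF, 60 °C
Reagents that add atoms: carbon monoxide, [C-]#[O+]; methanol, CO
Why: Palladium-catalysed methoxycarbonylation of a vinyl triflate (oxidative addition to zerovalent palladium, CO insertion, methanolysis of the acyl complex), which installs C7 on C6.

Step 4
Reactants: 4 methyl (4R)-4-[(tert-butyldimethylsilyl)oxy]-2,6,6-trimethylcyclohex-1-ene-1-carboxylate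
Product: 5 [(4R)-4-[(tert-butyldimethylsilyl)oxy]-2,6,6-trimethylcyclohex-1-en-1-yl]methanol
Conditions: i-Bu2AlH, CH2Cl2, –78 → 0 °C
Reagents that add atoms: none
Why: Aluminium hydride 1,2-reduction of a hindered enoate to the allylic alcohol, with the silyl ether and the tetrasubstituted alkene inert.

Step 5
Reactants: 5 [(4R)-4-[(tert-butyldimethylsilyl)oxy]-2,6,6-trimethylcyclohex-1-en-1-yl]methanol
Product: 7 ring A allylic phenyl sulfone (3R TBS ether), via allylic bromide 6 (not isolated)
Conditions: CBr4, PPh3, CH2Cl2, 0 °C; concentrate; PhSO2Na, DMF, rt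
Reagents that add atoms: sodium benzenesulfinate, [Na+].[O-]S(=O)c1ccccc1
Why: Appel bromination followed by S-alkylation of the sulfinate at the primary allylic carbon (SN2); an allylic shift would require attack on the fully substituted C5 and is not expected.

Step 6
Reactants: 8 crocetin dialdehyde, all-E 2,6,11,15-tetramethylhexadeca-2,4,6,8,10,12,14-heptaenedial
Product: 9 all-E 16,16-dimethoxy-2,6,11,15-tetramethylhexadeca-2,4,6,8,10,12,14-heptaenal
Conditions: HC(OMe)3 (1 equiv), pyridinium p-toluenesulfonate (cat.), MeOH/CH2Cl2, rt; Et3N quench; Et3N-deactivated silica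
Reagents that add atoms: trimethyl orthoformate, COC(OC)OC; methanol, CO
Why: Acid-catalysed acetalisation with a limiting amount of orthoformate should give the mono-acetal of the symmetric dialdehyde as the main component, with unreacted 8 and the bis-acetal (after mild hydrolysis) returned to the step.

Step 7
Reactants: 7 ring A allylic phenyl sulfone (3R TBS ether); 9 all-E 16,16-dimethoxy-2,6,11,15-tetramethylhexadeca-2,4,6,8,10,12,14-heptaenal
Product: 13 ring A C30 all-E aldehyde (3R TBS ether), via phosphate adduct 10 (not isolated), via dienyl sulfone 11 (not isolated), via C30 dimethyl acetal 12 (not isolated)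
Conditions: LiN(SiMe3)2 (1.1 equiv), THF, –78 °C; 9; ClP(O)(OEt)2; LiN(SiMe3)2 (3 equiv), –78 °C → rt; then aq. oxalic acid, THF, rt
Reagents that add atoms: water, O
Why: Julia-type sulfone–aldehyde addition run as a one-pot double elimination: the α-sulfonyl carbanion of 7 adds to the free formyl group of 9, the alkoxide is capped as phosphate 10, excess amide base removes phosphate (to 11) and then benzenesulfinate to give the C7≡C8 alkyne 12, and the base-stable dimethyl acetal is hydrolysed in the mildly acidic work-up, which the secondary TBS ether should tolerate.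

Step 8
Reactants: 2 (4R,6R)-4-[(tert-butyldimethylsilyl)oxy]-2,2,6-trimethylcyclohexan-1-one
Product: 15 (4S)-4-[(tert-butyldimethylsilyl)oxy]-2,6,6-trimethylcyclohex-2-en-1-one, via trimethylsilyl enol ether 14 (not isolated)
Conditions: LiN(i-Pr)2, THF, –78 → 0 °C; Me3SiCl; concentrate; Pd(OAc)2 (1 equiv), MeCN, rt
Reagents that add atoms: none
Why: Saegusa–Ito oxidation: the single possible silyl enol ether is converted by Pd(OAc)2 into the α-palladated ketone, which loses a ring β-hydrogen to give the conjugated enone and zerovalent palladium; the silyloxy centre is untouched and its descriptor changes from R to S only through the priority rules.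

Step 9
Reactants: 15 (4S)-4-[(tert-butyldimethylsilyl)oxy]-2,6,6-trimethylcyclohex-2-en-1-one; 16 methyl phenyl sulfone
Product: 17 (4S)-4-[(tert-butyldimethylsilyl)oxy]-2,6,6-trimethyl-1-[(phenylsulfonyl)methyl]cyclohex-2-en-1-ol (C1 epimers)
Conditions: 16, n-BuLi, THF, –78 °C; 15, –78 °C; AcOH, –78 °C
Reagents that add atoms: none
Why: Kinetic 1,2-addition of (phenylsulfonyl)methyllithium to an enone that has no α'-hydrogen to lose, quenched cold to prevent retro-addition; the carbonyl carbon becomes C6' and the new carbinol centre is of no consequence because it is destroyed in step 10.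

Step 10
Reactants: 17 (4S)-4-[(tert-butyldimethylsilyl)oxy]-2,6,6-trimethyl-1-[(phenylsulfonyl)methyl]cyclohex-2-en-1-ol
Product: 18 (6S)-6-[(tert-butyldimethylsilyl)oxy]-2,4,4-trimethyl-3-[(phenylsulfonyl)methyl]cyclohex-2-en-1-one
Conditions: pyridinium chlorochromate [C5H5NH][CrO3Cl], NaOAc, 4 Å molecular sieves, CH2Cl2, rt
Reagents that add atoms: pyridinium chlorochromate, [O-][Cr](=O)(=O)Cl.c1cc[nH+]cc1
Why: Babler–Dauben oxidative transposition: the tertiary allylic alcohol forms a chromate ester of hexavalent chromium, a [3,3]-shift delivers oxygen to C4', and the secondary allylic chromate collapses to the enone, as is known for the analogous β-hydroxy ester adducts of cyclohexenones; the acetate buffer protects the silyl ether and the C3' centre next to the new ketone.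

Step 11
Reactants: 18 (6S)-6-[(tert-butyldimethylsilyl)oxy]-2,4,4-trimethyl-3-[(phenylsulfonyl)methyl]cyclohex-2-en-1-one
Product: 19 (1R,6S)-6-[(tert-butyldimethylsilyl)oxy]-2,4,4-trimethyl-3-[(phenylsulfonyl)methyl]cyclohex-2-en-1-ol (3',4'-cis)
Conditions: LiBH(s-Bu)3, THF, –78 °C; then H2O
Reagents that add atoms: none
Why: Substrate-controlled 1,2-reduction (conjugate reduction is blocked by the fully substituted β-carbon C6'): the C3' silyloxy group sits pseudo-equatorial to avoid the axial C1' methyl, and the bulky hydride should enter from the side of the small C3' hydrogen, placing the new C4' hydroxyl cis to the silyloxy group (4'R).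

Step 12
Reactants: 19 (1R,6S)-6-[(tert-butyldimethylsilyl)oxy]-2,4,4-trimethyl-3-[(phenylsulfonyl)methyl]cyclohex-2-en-1-ol
Product: 20 ring B allylic phenyl sulfone, cis-(3'S,4'R) bis-TBS ether
Conditions: TBSOTf, 2,6-lutidine, CH2Cl2, 0 °C
Reagents that add atoms: tert-butyldimethylsilyl trifluoromethanesulfonate, CC(C)(C)[Si](C)(C)OS(=O)(=O)C(F)(F)F
Why: Silyl triflate silylation of a hindered secondary allylic alcohol under non-nucleophilic base, with no change at either stereocentre.

Step 13
Reactants: 20 ring B allylic phenyl sulfone, cis-(3'S,4'R) bis-TBS ether; 13 ring A C30 all-E aldehyde (3R TBS ether)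
Product: 23 (3R,3'S,4'R)-tris-TBS ether of the target, via phosphate adduct 21 (not isolated), via dienyl sulfone 22 (not isolated)
Conditions: LiN(SiMe3)2 (1.1 equiv), THF, –78 °C; 13; ClP(O)(OEt)2; LiN(SiMe3)2 (3 equiv), –78 °C → rt; dark, argon
Reagents that add atoms: none
Why: The amide base removes one C7' proton of 20, the sulfonyl-stabilised carbanion adds 1,2 to the C8' formyl group of 13 (making C7'–C8'), ClP(O)(OEt)2 caps the lithium alkoxide as phosphate 21, and further base expels first diethyl phosphate through the re-formed C7' carbanion (giving 1-sulfonyl diene 22) and then benzenesulfinate together with the vinylic C8' hydrogen, which leaves the C7'≡C8' triple bond. The closest known reaction type is the Julia-type addition of a sulfone anion to an aldehyde carried through as a one-pot double elimination to an alkyne, established for allylic sulfones and enals and already used in step 7. No ring is closed and no stereocentre is created: the two transient centres at C7' and C8' are erased, a triple bond raises no E/Z question, and the trisubstituted C9'=C10' bond keeps the E geometry it has in the dialdehyde. The step needs attack through C7' and not through the γ-carbon C5', which the sulfonyl group (charge held at C7') and the fully substituted, hindered C5' terminus should secure. It also needs the allyl anion not to push out the C4' silyloxy group in a vinylogous elimination, which is guarded by the reluctance of a silyloxide to leave, by –78 °C and by prompt capture with the aldehyde. The silyl ethers, the ring A enyne and the polyene are expected to be inert to the amide base.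

Step 14
Reactants: 23 (3R,3'S,4'R)-tris-TBS ether of the target
Product: 24 all-E (3R,3'S,4'R)-7,8,7',8'-tetradehydro-β,β-carotene-3,3',4'-triol (target)
Conditions: Bu4NF, THF, rt, dark, argon; chromatography and crystallisation in the dark
Reagents that add atoms: none
Why: Fluoride-driven cleavage of the three Si–O bonds (one at C3, two on the vicinal cis-diol) under conditions that should leave the polyene-diyne and all three stereocentres unchanged.

**Compound list**

1 | (4R,6R)-4-hydroxy-2,2,6-trimethylcyclohexan-1-one (actinol) | C[C@H]1C(=O)C(C)(C)C[C@H](O)C1 | starting material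
2 | (4R,6R)-4-[(tert-butyldimethylsilyl)oxy]-2,2,6-trimethylcyclohexan-1-one | C[C@H]1C(=O)C(C)(C)C[C@H](O[Si](C)(C)C(C)(C)C)C1 | intermediate
3 | (4R)-4-[(tert-butyldimethylsilyl)oxy]-2,6,6-trimethylcyclohex-1-en-1-yl trifluoromethanesulfonate | CC1=C(OS(=O)(=O)C(F)(F)F)C(C)(C)C[C@H](O[Si](C)(C)C(C)(C)C)C1 | intermediate
4 | methyl (4R)-4-[(tert-butyldimethylsilyl)oxy]-2,6,6-trimethylcyclohex-1-ene-1-carboxylate | CC1=C(C(=O)OC)C(C)(C)C[C@H](O[Si](C)(C)C(C)(C)C)C1 | intermediate
5 | [(4R)-4-[(tert-butyldimethylsilyl)oxy]-2,6,6-trimethylcyclohex-1-en-1-yl]methanol | CC1=C(CO)C(C)(C)C[C@H](O[Si](C)(C)C(C)(C)C)C1 | intermediate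
6 | (4R)-1-(bromomethyl)-4-[(tert-butyldimethylsilyl)oxy]-2,6,6-trimethylcyclohex-1-ene (allylic bromide, not isolated) | CC1=C(CBr)C(C)(C)C[C@H](O[Si](C)(C)C(C)(C)C)C1 | intermediate
7 | {[(4R)-4-[(tert-butyldimethylsilyl)oxy]-2,6,6-trimethylcyclohex-1-en-1-yl]methyl} phenyl sulfone (ring A sulfone, 3R) | CC1=C(CS(=O)(=O)c2ccccc2)C(C)(C)C[C@H](O[Si](C)(C)C(C)(C)C)C1 | intermediate
8 | crocetin dialdehyde, all-E 2,6,11,15-tetramethylhexadeca-2,4,6,8,10,12,14-heptaenedial | O=C/C(C)=C/C=C/C(C)=C/C=C/C=C(C)/C=C/C=C(\C)C=O | starting material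
9 | all-E 16,16-dimethoxy-2,6,11,15-tetramethylhexadeca-2,4,6,8,10,12,14-heptaenal (mono-acetal) | COC(OC)/C(C)=C/C=C/C(C)=C/C=C/C=C(C)/C=C/C=C(\C)C=O | intermediate
10 | β-(diethoxyphosphoryloxy) sulfone from 7 and 9 (C7/C8 diastereomers, not isolated) | CC1=C(C(C(OP(=O)(OCC)OCC)/C(C)=C/C=C/C(C)=C/C=C/C=C(C)/C=C/C=C(\C)C(OC)OC)S(=O)(=O)c2ccccc2)C(C)(C)C[C@H](O[Si](C)(C)C(C)(C)C)C1 | intermediate
11 | C7-(phenylsulfonyl) C7=C8 diene dimethyl acetal (C7=C8 isomers, not isolated) | CC1=C(C(=C/C(C)=C/C=C/C(C)=C/C=C/C=C(C)/C=C/C=C(\C)C(OC)OC)S(=O)(=O)c2ccccc2)C(C)(C)C[C@H](O[Si](C)(C)C(C)(C)C)C1 | intermediate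
12 | ring A C30 all-E 7,8-didehydro dimethyl acetal, (3R) TBS ether (not isolated) | CC1=C(C#C/C(C)=C/C=C/C(C)=C/C=C/C=C(C)/C=C/C=C(\C)C(OC)OC)C(C)(C)C[C@H](O[Si](C)(C)C(C)(C)C)C1 | intermediate
13 | ring A C30 all-E 7,8-didehydro aldehyde, (3R) TBS ether | CC1=C(C#C/C(C)=C/C=C/C(C)=C/C=C/C=C(C)/C=C/C=C(\C)C=O)C(C)(C)C[C@H](O[Si](C)(C)C(C)(C)C)C1 | intermediate
14 | (4R)-4-[(tert-butyldimethylsilyl)oxy]-2,6,6-trimethyl-1-[(trimethylsilyl)oxy]cyclohex-1-ene (not isolated) | CC1=C(O[Si](C)(C)C)C(C)(C)C[C@H](O[Si](C)(C)C(C)(C)C)C1 | intermediate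
15 | (4S)-4-[(tert-butyldimethylsilyl)oxy]-2,6,6-trimethylcyclohex-2-en-1-one | CC1=C[C@@H](O[Si](C)(C)C(C)(C)C)CC(C)(C)C1=O | intermediate
16 | methyl phenyl sulfone | CS(=O)(=O)c1ccccc1 | starting material
17 | (4S)-4-[(tert-butyldimethylsilyl)oxy]-2,6,6-trimethyl-1-[(phenylsulfonyl)methyl]cyclohex-2-en-1-ol (C1 epimers) | CC1=C[C@@H](O[Si](C)(C)C(C)(C)C)CC(C)(C)C1(O)CS(=O)(=O)c2ccccc2 | intermediate
18 | (6S)-6-[(tert-butyldimethylsilyl)oxy]-2,4,4-trimethyl-3-[(phenylsulfonyl)methyl]cyclohex-2-en-1-one | O=S(=O)(c1ccccc1)CC2=C(C)C(=O)[C@@H](O[Si](C)(C)C(C)(C)C)CC2(C)C | intermediate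
19 | (1R,6S)-6-[(tert-butyldimethylsilyl)oxy]-2,4,4-trimethyl-3-[(phenylsulfonyl)methyl]cyclohex-2-en-1-ol (cis) | O=S(=O)(c1ccccc1)CC2=C(C)[C@@H](O)[C@@H](O[Si](C)(C)C(C)(C)C)CC2(C)C | intermediate
20 | {[(3R,4S)-3,4-bis[(tert-butyldimethylsilyl)oxy]-2,6,6-trimethylcyclohex-1-en-1-yl]methyl} phenyl sulfone (ring B sulfone, cis, 3'S,4'R in carotenoid numbering) | O=S(=O)(c1ccccc1)CC2=C(C)[C@@H](O[Si](C)(C)C(C)(C)C)[C@@H](O[Si](C)(C)C(C)(C)C)CC2(C)C | intermediate
21 | β-(diethoxyphosphoryloxy) sulfone from 20 and 13 (C7'/C8' diastereomers, not isolated) | CC1=C(C#C/C(C)=C/C=C/C(C)=C/C=C/C=C(C)/C=C/C=C(\C)C(OP(=O)(OCC)OCC)C(S(=O)(=O)c2ccccc2)C2=C(C)[C@@H](O[Si](C)(C)C(C)(C)C)[C@@H](O[Si](C)(C)C(C)(C)C)CC2(C)C)C(C)(C)C[C@H](O[Si](C)(C)C(C)(C)C)C1 | intermediate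
22 | C7'-(phenylsulfonyl) C7'=C8' diene, tris-TBS ether (C7'=C8' isomers, not isolated) | CC1=C(C#C/C(C)=C/C=C/C(C)=C/C=C/C=C(C)/C=C/C=C(\C)C=C(S(=O)(=O)c2ccccc2)C2=C(C)[C@@H](O[Si](C)(C)C(C)(C)C)[C@@H](O[Si](C)(C)C(C)(C)C)CC2(C)C)C(C)(C)C[C@H](O[Si](C)(C)C(C)(C)C)C1 | intermediate
23 | all-E (3R,3'S,4'R)-3,3',4'-tris[(tert-butyldimethylsilyl)oxy]-7,8,7',8'-tetradehydro-β,β-carotene | CC1=C(C#C/C(C)=C/C=C/C(C)=C/C=C/C=C(C)/C=C/C=C(\C)C#CC2=C(C)[C@@H](O[Si](C)(C)C(C)(C)C)[C@@H](O[Si](C)(C)C(C)(C)C)CC2(C)C)C(C)(C)C[C@H](O[Si](C)(C)C(C)(C)C)C1 | intermediate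
24 | all-E (3R,3'S,4'R)-7,8,7',8'-tetradehydro-β,β-carotene-3,3',4'-triol (CNP0323983.1) | CC1=C(C#C/C(C)=C/C=C/C(C)=C/C=C/C=C(C)/C=C/C=C(\C)C#CC2=C(C)[C@@H](O)[C@@H](O)CC2(C)C)C(C)(C)C[C@H](O)C1 | target

**Totals**

Total step count: 14.
Longest linear sequence: 8 steps (1, 8, 9, 10, 11, 12, 13, 14 from actinol; the ring A branch 1, 2, 3, 4, 5, 7, 13, 14 is equally long).

**Steps most likely to fail**

1. Step 13. The lithiated allylic sulfone may expel the C4' silyloxy group in a vinylogous elimination before it meets the aldehyde, or the sequence may stall at the dienyl sulfone because the second elimination is slow on this hindered ring. The fallback sets out from 20 and 13 and returns at 23 by a staged Julia-type sequence with isolated intermediates. Compound 20 is lithiated with n-BuLi in THF at –78 °C, treated at once with 13 and quenched cold with AcOH to give the β-hydroxy sulfone F1. Acetylation (Ac2O, DMAP, pyridine) gives the β-acetoxy sulfone F2. Excess KOt-Bu in THF at 0 °C then removes acetate and benzenesulfinate in turn to give 23. Each stage can be followed and corrected on its own, and the anion lives only for the moment of the addition.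

2. Step 9. The sulfonyl carbanion may add reversibly to the hindered ketone and fall back to the enone, or it may drift to conjugate addition at the unsubstituted β-carbon. The fallback sets out from 15 and returns at 17. The harder and more nucleophilic (phenylthio)methyllithium (thioanisole, n-BuLi, 1,4-diazabicyclo[2.2.2]octane, THF, 0 °C, then 15 at –78 °C) adds irreversibly to the carbonyl group to give the β-hydroxy sulfide F3. Oxidation at sulfur with KHSO5 (as 2KHSO5·KHSO4·K2SO4) in MeOH/H2O at 0 °C then gives sulfone 17.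

3. Step 11. Facial selectivity may be poor, with hydride delivered from the face next to the silyloxy group so that the trans diol derivative forms. The fallback sets out from 18 and returns at 19 by setting C4' through inversion. Reduction with NaBH4 and CeCl3·7H2O in MeOH (Luche conditions, small hydride, axial attack) is used to give the trans alcohol F4. Mitsunobu reaction with 4-nitrobenzoic acid, PPh3 and diisopropyl azodicarboxylate in THF then inverts C4' to give the cis 4-nitrobenzoate F5. Methanolysis with K2CO3 in MeOH releases 19.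

**Further compounds**

F1 | step 13 | β-hydroxy sulfone from 20 and 13 (C7'/C8' diastereomers) | CC1=C(C#C/C(C)=C/C=C/C(C)=C/C=C/C=C(C)/C=C/C=C(\C)C(O)C(S(=O)(=O)c2ccccc2)C2=C(C)[C@@H](O[Si](C)(C)C(C)(C)C)[C@@H](O[Si](C)(C)C(C)(C)C)CC2(C)C)C(C)(C)C[C@H](O[Si](C)(C)C(C)(C)C)C1
F2 | step 13 | β-acetoxy sulfone from F1 (C7'/C8' diastereomers) | CC1=C(C#C/C(C)=C/C=C/C(C)=C/C=C/C=C(C)/C=C/C=C(\C)C(OC(C)=O)C(S(=O)(=O)c2ccccc2)C2=C(C)[C@@H](O[Si](C)(C)C(C)(C)C)[C@@H](O[Si](C)(C)C(C)(C)C)CC2(C)C)C(C)(C)C[C@H](O[Si](C)(C)C(C)(C)C)C1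
F3 | step 9 | (4S)-4-[(tert-butyldimethylsilyl)oxy]-2,6,6-trimethyl-1-[(phenylthio)methyl]cyclohex-2-en-1-ol (C1 epimers) | CC1=C[C@@H](O[Si](C)(C)C(C)(C)C)CC(C)(C)C1(O)CSc2ccccc2
F4 | step 11 | (1S,6S)-6-[(tert-butyldimethylsilyl)oxy]-2,4,4-trimethyl-3-[(phenylsulfonyl)methyl]cyclohex-2-en-1-ol (trans) | O=S(=O)(c1ccccc1)CC2=C(C)[C@H](O)[C@@H](O[Si](C)(C)C(C)(C)C)CC2(C)C
F5 | step 11 | (1R,6S)-6-[(tert-butyldimethylsilyl)oxy]-2,4,4-trimethyl-3-[(phenylsulfonyl)methyl]cyclohex-2-en-1-yl 4-nitrobenzoate (cis) | O=S(=O)(c1ccccc1)CC2=C(C)[C@@H](OC(=O)c3ccc(cc3)[N+](=O)[O-])[C@@H](O[Si](C)(C)C(C)(C)C)CC2(C)C
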